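## Plan

1. Cuts: C11=C12 and C11′=C12′ (two Wittig olefinations around a C10 bis-phosphonium salt), the C19–O ester bond, C7–C8 (2-furyllithium + allylic bromide, the furan being a masked C8 ketone / C9=C10 / C11 aldehyde), and in the keto-end ring C4–C5 together with C6–C1.
2. Enabling feature: the 3-hydroxy-β-ring has its oxygen at C3 para to C6 and its only C=C at C5=C6, which is a cyclohexa-1,4-diene at the enol-ether level. A 2-silyloxydiene from mesityl oxide (C1–C4 with the gem-dimethyl group) and ethyl but-2-ynoate (C5≡C6 with C18 and C7) give it in one Diels–Alder reaction.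
3. Forward, keto end: β-ring by cycloaddition, C3 ketone reduced, C7 bromide, furan alkylation, 19-O-acylation, furan opening to the (E)-4-oxo-enal C8–C11.
4. Forward, ε end and chain: (R)-α-ionone is extended to the C15 nitrile, oxidised at C3′, reduced and converted to the C15 hydroxy aldehyde. This is joined to the C10 bis-ylide, and the resulting C25 salt is joined to the oxo-enal at C11=C12 in the last step.
5. Stereochemistry: C3 (R) from ketoreductase reduction of the prochiral ring ketone; C6′ from (R)-α-ionone; C3′ (R) from an oxazaborolidine reduction that the ring conformation reinforces.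
6. Alkene geometry: the 2-enoate and the C10 unit are bought as E isomers; C9=C10 is set by iodine equilibration and the new disubstituted bonds by thermal equilibration.

Key step: step 2

Assumption: (R)-α-ionone is bought as the single enantiomer (the racemate would first need a resolution).
Remark: the Wittig steps are expected to give E/Z mixtures at the new disubstituted double bonds; these are carried on and equilibrated to the all-E compound at the end of step 18. All polyene steps are run under argon in the dark.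

## Route

Step 1
Reactants: 1 mesityl oxide (4-methylpent-3-en-2-one)
Product: 3 4-methyl-2-(trimethylsilyloxy)penta-1,3-diene, via lithium dienolate 2 (not isolated)
Conditions: LiN(iPr)2 (1.05 equiv), THF, −78 °C; then Me3SiCl, −78 → 0 °C
Reagents that add atoms: chlorotrimethylsilane, C[Si](C)(C)Cl
Why: Kinetic deprotonation of the methyl ketone by the hindered amide gives the cross-conjugated lithium dienolate, which is O-silylated (silyl enol ether formation) to the 2-silyloxydiene that carries the future C1 gem-dimethyl terminus.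

Step 2
Reactants: 3 4-methyl-2-(trimethylsilyloxy)penta-1,3-diene; 4 ethyl but-2-ynoate
Product: 6 ethyl 2,6,6-trimethyl-4-oxocyclohex-1-ene-1-carboxylate, via silyl dienol ether cycloadduct 5 (not isolated)
Conditions: neat, 3 (2 equiv), BHT (cat.), sealed tube, 160 °C; then 0.5 M HCl, THF, 0 °C
Reagents that add atoms: none
Why: A thermal [4+2] cycloaddition (Diels–Alder reaction) of the electron-rich 2-silyloxydiene with the acetylenic ester forms C4–C5 and C6–C1 and gives the cyclohexa-1,4-diene whose ester-conjugated C5=C6 bond is that of the target, after which brief cold acid cleaves the silyl enol ether with C-protonation at C2 to the C3 ketone. The closest known reaction type is the cycloaddition of 2-silyloxy-1,3-dienes with alkynoates and ynones, including the asynchronous Mukaiyama–Michael-like variants known for dienes with a fully substituted terminus. The six-membered ring closes by intermolecular [4+2] addition across the diene termini, and in the stepwise limit the second bond forms by 6-endo attack of the allenoate carbon C6 on the silyloxyallyl cation terminus C1. No stereocentre is created, since the adduct is achiral, so C3 is left to step 3. The step needs para regiochemistry (ester-bearing carbon on C6, para to the C3 oxygen), and this is secured by the match of the largest HOMO coefficient at the CH2 terminus of the diene with the β-carbon of the ynoate. The cis-methyl group at the diene terminus slows the reaction, which is why excess diene, high concentration and heat are used, and the short cold hydrolysis is meant to keep the C5=C6 bond from moving into conjugation with the ketone.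

Step 3
Reactants: 6 ethyl 2,6,6-trimethyl-4-oxocyclohex-1-ene-1-carboxylate
Product: 7 ethyl (4R)-4-hydroxy-2,6,6-trimethylcyclohex-1-ene-1-carboxylate
Conditions: (R)-selective ketoreductase (NADPH-dependent alcohol dehydrogenase), NADP+ (cat.), iPrOH (10 vol%), phosphate buffer pH 7.0, 30 °C
Reagents that add atoms: none
Why: Enzymatic ketone reduction by a ketoreductase chosen from a panel for the (R)-alcohol should distinguish the CH2–C(CH3)2 flank from the CH2–C(CH3)= flank, which no small hydride reagent does, and the neutral buffer should keep the β,γ-unsaturated ketone from isomerising.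

Step 4
Reactants: 7 ethyl (4R)-4-hydroxy-2,6,6-trimethylcyclohex-1-ene-1-carboxylate
Product: 8 ethyl (4R)-4-(tert-butyldimethylsilyloxy)-2,6,6-trimethylcyclohex-1-ene-1-carboxylate
Conditions: tBuMe2SiCl, imidazole, DMF, 23 °C
Reagents that add atoms: tert-butyldimethylsilyl chloride, CC(C)(C)[Si](C)(C)Cl
Why: Standard silylation of the secondary alcohol masks the acidic proton for the hydride and organolithium steps 5–7.

Step 5
Reactants: 8 ethyl (4R)-4-(tert-butyldimethylsilyloxy)-2,6,6-trimethylcyclohex-1-ene-1-carboxylate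
Product: 9 [(4R)-4-(tert-butyldimethylsilyloxy)-2,6,6-trimethylcyclohex-1-en-1-yl]methanol
Conditions: iBu2AlH (2.5 equiv), CH2Cl2, −78 → 0 °C; aq. KNaC4H4O6 (potassium sodium tartrate)
Reagents that add atoms: none
Why: 1,2-Reduction of the hindered conjugated ester by the aluminium hydride gives the allylic alcohol (C7 at the CH2 level) and leaves the silyl ether and the tetrasubstituted alkene untouched.

Step 6
Reactants: 9 [(4R)-4-(tert-butyldimethylsilyloxy)-2,6,6-trimethylcyclohex-1-en-1-yl]methanol
Product: 10 {[(1R)-4-(bromomethyl)-3,5,5-trimethylcyclohex-3-en-1-yl]oxy}(tert-butyl)dimethylsilane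
Conditions: CBr4, PPh3, 2,6-lutidine, CH2Cl2, −20 → 0 °C; used crude
Reagents that add atoms: carbon tetrabromide, BrC(Br)(Br)Br
Why: In the Appel reaction the oxyphosphonium ion is displaced by bromide at the primary allylic carbon under neutral conditions that the silyl ether tolerates; the labile bromide is used at once.

Step 7
Reactants: 10 {[(1R)-4-(bromomethyl)-3,5,5-trimethylcyclohex-3-en-1-yl]oxy}(tert-butyl)dimethylsilane; 11 furan-3-ylmethanol
Product: 13 (2-{[(4R)-4-(tert-butyldimethylsilyloxy)-2,6,6-trimethylcyclohex-1-en-1-yl]methyl}furan-3-yl)methanol, via dilithiated furanmethanol 12 (not isolated)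
Conditions: 11, n-BuLi (2.2 equiv), THF, −78 → 0 °C; then 10, −78 → 23 °C
Reagents that add atoms: none
Why: Alkoxide-directed ortho-lithiation of the furan occurs at C2 (between the ring oxygen and the CH2OLi group), and the 2-furyllithium displaces the primary allylic bromide (SN2) to form C7–C8, attack with allylic shift being disfavoured because it would hit a fully substituted ring carbon.

Step 8
Reactants: 13 (2-{[(4R)-4-(tert-butyldimethylsilyloxy)-2,6,6-trimethylcyclohex-1-en-1-yl]methyl}furan-3-yl)methanol; 14 (2E)-dodec-2-enoic acid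
Product: 15 (2-{[(4R)-4-(tert-butyldimethylsilyloxy)-2,6,6-trimethylcyclohex-1-en-1-yl]methyl}furan-3-yl)methyl (2E)-dodec-2-enoate
Conditions: DCC, DMAP (0.1 equiv), CH2Cl2, 0 → 23 °C
Reagents that add atoms: none
Why: Steglich esterification (carbodiimide activation, acyl transfer by DMAP) of the primary alcohol installs the C19 ester, and the conjugated E double bond of the acid should be retained under these mild conditions.

Step 9
Reactants: 15 (2-{[(4R)-4-(tert-butyldimethylsilyloxy)-2,6,6-trimethylcyclohex-1-en-1-yl]methyl}furan-3-yl)methyl (2E)-dodec-2-enoate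
Product: 16 (2-{[(4R)-4-hydroxy-2,6,6-trimethylcyclohex-1-en-1-yl]methyl}furan-3-yl)methyl (2E)-dodec-2-enoate
Conditions: HF·pyridine, pyridine, THF, 0 → 23 °C
Reagents that add atoms: none
Why: Fluoride-mediated silyl ether cleavage under buffered, non-basic conditions frees the C3 hydroxyl, and the furan, the enoate ester and the ring alkene are inert to it.

Step 10
Reactants: 16 (2-{[(4R)-4-hydroxy-2,6,6-trimethylcyclohex-1-en-1-yl]methyl}furan-3-yl)methyl (2E)-dodec-2-enoate
Product: 18 (2E)-2-{2-[(4R)-4-hydroxy-2,6,6-trimethylcyclohex-1-en-1-yl]acetyl}-4-oxobut-2-en-1-yl (2E)-dodec-2-enoate, via cis-oxoenal 17 (not isolated)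
Conditions: NBS (1.0 equiv), NaHCO3, acetone/H2O (10:1), −20 °C; then I2 (2 mol%), CH2Cl2, 23 °C
Reagents that add atoms: water, O
Why: Oxidative furan ring opening (bromination at the free α-position, addition of water at the substituted α-carbon, loss of HBr) unveils the C8 ketone and the C11 aldehyde as the cis-enedicarbonyl compound, and iodine-catalysed equilibration should give the more stable E isomer with C8 and C11 trans; the electron-rich furan should out-compete the shielded tetrasubstituted ring alkene for one equivalent of NBS at low temperature.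

Step 11
Reactants: 19 (R)-α-ionone
Product: 20 (2E,4E)-3-methyl-5-[(1R)-2,6,6-trimethylcyclohex-2-en-1-yl]penta-2,4-dienenitrile
Conditions: (EtO)2P(O)CH2CN, NaH, THF, 0 → 23 °C
Reagents that add atoms: diethyl cyanomethylphosphonate, CCOP(=O)(CC#N)OCC
Why: Horner–Wadsworth–Emmons olefination of the methyl ketone should give the dienenitrile mainly as the 2E isomer (the minor 2Z isomer is removed by chromatography), and the stabilised phosphonate anion is too weak a base to deprotonate the ring stereocentre.

Step 12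
Reactants: 20 (2E,4E)-3-methyl-5-[(1R)-2,6,6-trimethylcyclohex-2-en-1-yl]penta-2,4-dienenitrile
Product: 21 (2E,4E)-3-methyl-5-[(1R)-2,6,6-trimethyl-4-oxocyclohex-2-en-1-yl]penta-2,4-dienenitrile
Conditions: tBuOOH (70% aq., 5 equiv), Rh2(C6H10NO)4 (dirhodium tetracaprolactamate, 1 mol%), 1,2-dichloroethane, 40 °C
Reagents that add atoms: tert-butyl hydroperoxide, CC(C)(C)OO
Why: Radical allylic C–H oxidation by tert-butylperoxy radicals at the ring CH2 next to the trisubstituted alkene gives the enone, as known for α-ionone itself; the tertiary allylic C–H is shielded by the gem-dimethyl and vinyl methyl groups, and base-free conditions avoid epimerisation of this now vinylogously acidic centre.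

Step 13
Reactants: 21 (2E,4E)-3-methyl-5-[(1R)-2,6,6-trimethyl-4-oxocyclohex-2-en-1-yl]penta-2,4-dienenitrile
Product: 22 (2E,4E)-5-[(1R,4R)-4-hydroxy-2,6,6-trimethylcyclohex-2-en-1-yl]-3-methylpenta-2,4-dienenitrile
Conditions: (S)-2-methyl-CBS-oxazaborolidine (0.2 equiv), catecholborane (1.5 equiv), toluene, −78 °C
Reagents that add atoms: none
Why: In the Corey–Bakshi–Shibata reduction the enone binds the (S)-oxazaborolidine with the alkenyl flank as the large group, so hydride goes to the face that gives the (4R)-allylic alcohol; the substrate should favour the same face, since attack anti to the axial methyl of the gem-dimethyl carbon in the conformer with a pseudoaxial side chain leads to the 1,4-trans alcohol, and the nitrile is inert at −78 °C.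

Step 14
Reactants: 22 (2E,4E)-5-[(1R,4R)-4-hydroxy-2,6,6-trimethylcyclohex-2-en-1-yl]-3-methylpenta-2,4-dienenitrile
Product: 24 (2E,4E)-5-[(1R,4R)-4-hydroxy-2,6,6-trimethylcyclohex-2-en-1-yl]-3-methylpenta-2,4-dienal, via aldimine 23 (not isolated)
Conditions: iBu2AlH (2.5 equiv), CH2Cl2, −78 °C; then wet SiO2, aq. KNaC4H4O6 (potassium sodium tartrate), 0 °C
Reagents that add atoms: water, O
Why: Partial reduction of the nitrile by the aluminium hydride stops at the N-aluminated aldimine (the first equivalent is consumed by the hydroxyl group), and buffered hydrolysis releases the dienal without exposing the allylic alcohol to acid.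

Step 15
Reactants: 25 (2E,4E,6E)-2,7-dimethylocta-2,4,6-trienedial
Product: 26 (2E,4E,6E)-2,7-dimethylocta-2,4,6-triene-1,8-diol
Conditions: NaBH4, MeOH/CH2Cl2, 0 °C
Reagents that add atoms: none
Why: Borohydride reduces both conjugated aldehydes 1,2 and leaves the triene geometry unchanged.

Step 16
Reactants: 26 (2E,4E,6E)-2,7-dimethylocta-2,4,6-triene-1,8-diol
Product: 27 [(2E,4E,6E)-2,7-dimethylocta-2,4,6-triene-1,8-diyl]bis(triphenylphosphonium) dibromide
Conditions: PPh3·HBr (2.1 equiv), MeOH, 23 °C
Reagents that add atoms: triphenylphosphine hydrobromide, [Br-].[PH+](c1ccccc1)(c1ccccc1)c1ccccc1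
Why: Allylic alcohols react with triphenylphosphine hydrobromide by ionisation to the stabilised trienyl cation and capture by the phosphine, the standard entry to polyenyl Wittig salts, and the E geometry is the thermodynamic one.

Step 17
Reactants: 24 (2E,4E)-5-[(1R,4R)-4-hydroxy-2,6,6-trimethylcyclohex-2-en-1-yl]-3-methylpenta-2,4-dienal; 27 [(2E,4E,6E)-2,7-dimethylocta-2,4,6-triene-1,8-diyl]bis(triphenylphosphonium) dibromide
Product: 29 [(2E,4E,6E,8E,10E,12E)-13-[(1R,4R)-4-hydroxy-2,6,6-trimethylcyclohex-2-en-1-yl]-2,7,11-trimethyltrideca-2,4,6,8,10,12-hexaen-1-yl]triphenylphosphonium bromide, via mono-ylide 28 (not isolated)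
Conditions: 27 (3 equiv), NaOMe (1.0 equiv, slow addition), CH2Cl2/MeOH, −10 → 23 °C, dark
Reagents that add atoms: none
Why: Wittig olefination of the aldehyde with the mono-ylide from an excess of the bis-salt and one equivalent of slowly added base forms C11′=C12′ and leaves the second phosphonium group intact, so the C25 salt arises without the acid that an alcohol-to-phosphonium conversion would need and that the allylic C3′–OH does not tolerate; the 8E isomer is shown and the 8Z isomer is carried along.

Step 18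
Reactants: 29 the C25 phosphonium bromide of step 17; 18 (2E)-2-{2-[(4R)-4-hydroxy-2,6,6-trimethylcyclohex-1-en-1-yl]acetyl}-4-oxobut-2-en-1-yl (2E)-dodec-2-enoate
Product: 31 siphonein, (3R,3′R,6′R)-3,3′-dihydroxy-8-oxo-7,8-dihydro-β,ε-caroten-19-yl (2E)-dodec-2-enoate (all-E), via C25 ylide 30 (not isolated)
Conditions: 1,2-epoxybutane (solvent), 60 °C, argon, dark; then n-heptane/EtOAc, 80 °C
Reagents that add atoms: none
Why: Wittig olefination under neutral conditions (the epoxide scavenges HBr and releases the ylide slowly) joins C12 to the aldehyde carbon C11, which is far more electrophilic than the hindered C8 ketone, without harming the allylic ester and with no protecting group left to remove; the hindered Z isomers at C11=C12 and C11′=C12′ should then equilibrate thermally to the all-E polyene.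

## Compound list

1 | mesityl oxide | CC(=O)C=C(C)C | starting material
2 | lithium 4-methylpenta-1,3-dien-2-olate | [Li]OC(=C)C=C(C)C | intermediate
3 | 4-methyl-2-(trimethylsilyloxy)penta-1,3-diene | C=C(O[Si](C)(C)C)C=C(C)C | intermediate
4 | ethyl but-2-ynoate | CC#CC(=O)OCC | starting material
5 | ethyl 2,6,6-trimethyl-4-(trimethylsilyloxy)cyclohexa-1,4-diene-1-carboxylate | CCOC(=O)C1=C(C)CC(O[Si](C)(C)C)=CC1(C)C | intermediate
6 | ethyl 2,6,6-trimethyl-4-oxocyclohex-1-ene-1-carboxylate | CCOC(=O)C1=C(C)CC(=O)CC1(C)C | intermediate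
7 | ethyl (4R)-4-hydroxy-2,6,6-trimethylcyclohex-1-ene-1-carboxylate | CCOC(=O)C1=C(C)C[C@@H](O)CC1(C)C | intermediate
8 | ethyl (4R)-4-(tert-butyldimethylsilyloxy)-2,6,6-trimethylcyclohex-1-ene-1-carboxylate | CCOC(=O)C1=C(C)C[C@@H](O[Si](C)(C)C(C)(C)C)CC1(C)C | intermediate
9 | [(4R)-4-(tert-butyldimethylsilyloxy)-2,6,6-trimethylcyclohex-1-en-1-yl]methanol | OCC1=C(C)C[C@@H](O[Si](C)(C)C(C)(C)C)CC1(C)C | intermediate
10 | {[(1R)-4-(bromomethyl)-3,5,5-trimethylcyclohex-3-en-1-yl]oxy}(tert-butyl)dimethylsilane | BrCC1=C(C)C[C@@H](O[Si](C)(C)C(C)(C)C)CC1(C)C | intermediate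
11 | furan-3-ylmethanol | OCc1ccoc1 | starting material
12 | 2-lithio-3-(lithiooxymethyl)furan | [Li]OCc1ccoc1[Li] | intermediate
13 | (2-{[(4R)-4-(tert-butyldimethylsilyloxy)-2,6,6-trimethylcyclohex-1-en-1-yl]methyl}furan-3-yl)methanol | OCc1ccoc1CC1=C(C)C[C@@H](O[Si](C)(C)C(C)(C)C)CC1(C)C | intermediate
14 | (2E)-dodec-2-enoic acid | CCCCCCCCC/C=C/C(=O)O | starting material
15 | (2-{[(4R)-4-(tert-butyldimethylsilyloxy)-2,6,6-trimethylcyclohex-1-en-1-yl]methyl}furan-3-yl)methyl (2E)-dodec-2-enoate | CCCCCCCCC/C=C/C(=O)OCc1ccoc1CC1=C(C)C[C@@H](O[Si](C)(C)C(C)(C)C)CC1(C)C | intermediate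
16 | (2-{[(4R)-4-hydroxy-2,6,6-trimethylcyclohex-1-en-1-yl]methyl}furan-3-yl)methyl (2E)-dodec-2-enoate | CCCCCCCCC/C=C/C(=O)OCc1ccoc1CC1=C(C)C[C@@H](O)CC1(C)C | intermediate
17 | (2Z)-2-{2-[(4R)-4-hydroxy-2,6,6-trimethylcyclohex-1-en-1-yl]acetyl}-4-oxobut-2-en-1-yl (2E)-dodec-2-enoate | CCCCCCCCC/C=C/C(=O)OC/C(=C/C=O)C(=O)CC1=C(C)C[C@@H](O)CC1(C)C | intermediate
18 | (2E)-2-{2-[(4R)-4-hydroxy-2,6,6-trimethylcyclohex-1-en-1-yl]acetyl}-4-oxobut-2-en-1-yl (2E)-dodec-2-enoate | CCCCCCCCC/C=C/C(=O)OC\C(=C/C=O)C(=O)CC1=C(C)C[C@@H](O)CC1(C)C | intermediate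
19 | (R)-α-ionone, (3E)-4-[(1R)-2,6,6-trimethylcyclohex-2-en-1-yl]but-3-en-2-one | CC(=O)/C=C/[C@H]1C(C)=CCCC1(C)C | starting material
20 | (2E,4E)-3-methyl-5-[(1R)-2,6,6-trimethylcyclohex-2-en-1-yl]penta-2,4-dienenitrile | N#C/C=C(C)/C=C/[C@H]1C(C)=CCCC1(C)C | intermediate
21 | (2E,4E)-3-methyl-5-[(1R)-2,6,6-trimethyl-4-oxocyclohex-2-en-1-yl]penta-2,4-dienenitrile | N#C/C=C(C)/C=C/[C@H]1C(C)=CC(=O)CC1(C)C | intermediate
22 | (2E,4E)-5-[(1R,4R)-4-hydroxy-2,6,6-trimethylcyclohex-2-en-1-yl]-3-methylpenta-2,4-dienenitrile | N#C/C=C(C)/C=C/[C@H]1C(C)=C[C@H](O)CC1(C)C | intermediate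
23 | (2E,4E)-5-[(1R,4R)-4-hydroxy-2,6,6-trimethylcyclohex-2-en-1-yl]-3-methylpenta-2,4-dien-1-imine (present as its N-diisobutylaluminium derivative; free imine shown) | N=C/C=C(C)/C=C/[C@H]1C(C)=C[C@H](O)CC1(C)C | intermediate
24 | (2E,4E)-5-[(1R,4R)-4-hydroxy-2,6,6-trimethylcyclohex-2-en-1-yl]-3-methylpenta-2,4-dienal | O=C/C=C(C)/C=C/[C@H]1C(C)=C[C@H](O)CC1(C)C | intermediate
25 | (2E,4E,6E)-2,7-dimethylocta-2,4,6-trienedial | O=C/C(C)=C/C=C/C=C(C)/C=O | starting material
26 | (2E,4E,6E)-2,7-dimethylocta-2,4,6-triene-1,8-diol | OC/C(C)=C/C=C/C=C(C)/CO | intermediate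
27 | [(2E,4E,6E)-2,7-dimethylocta-2,4,6-triene-1,8-diyl]bis(triphenylphosphonium) dibromide | [Br-].[Br-].C(/C(C)=C/C=C/C=C(C)/C[P+](c1ccccc1)(c1ccccc1)c1ccccc1)[P+](c1ccccc1)(c1ccccc1)c1ccccc1 | intermediate
28 | mono-ylide of 27, [(2E,4E,6E)-2,7-dimethyl-8-(triphenylphosphoranylidene)octa-2,4,6-trien-1-yl]triphenylphosphonium bromide | [Br-].C(/C(C)=C/C=C/C=C(C)/C=P(c1ccccc1)(c1ccccc1)c1ccccc1)[P+](c1ccccc1)(c1ccccc1)c1ccccc1 | intermediate
29 | [(2E,4E,6E,8E,10E,12E)-13-[(1R,4R)-4-hydroxy-2,6,6-trimethylcyclohex-2-en-1-yl]-2,7,11-trimethyltrideca-2,4,6,8,10,12-hexaen-1-yl]triphenylphosphonium bromide (8E shown, accompanied by the 8Z isomer) | [Br-].C(/C(C)=C/C=C/C=C(C)/C=C/C=C(C)/C=C/[C@H]1C(C)=C[C@H](O)CC1(C)C)[P+](c1ccccc1)(c1ccccc1)c1ccccc1 | intermediate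
30 | ylide of 29, (1R,4R)-3,5,5-trimethyl-4-[(1E,3E,5E,7E,9E,11E)-3,7,12-trimethyl-13-(triphenylphosphoranylidene)trideca-1,3,5,7,9,11-hexaen-1-yl]cyclohex-2-en-1-ol | C(/C(C)=C/C=C/C=C(C)/C=C/C=C(C)/C=C/[C@H]1C(C)=C[C@H](O)CC1(C)C)=P(c1ccccc1)(c1ccccc1)c1ccccc1 | intermediate
31 | siphonein, (3R,3′R,6′R)-3,3′-dihydroxy-8-oxo-7,8-dihydro-β,ε-caroten-19-yl (2E)-dodec-2-enoate | CCCCCCCCC/C=C/C(=O)OC\C(=C/C=C/C(C)=C/C=C/C=C(C)/C=C/C=C(C)/C=C/[C@H]1C(C)=C[C@H](O)CC1(C)C)C(=O)CC1=C(C)C[C@@H](O)CC1(C)C | target

## Step count and risks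

Total: 18 steps. Longest linear sequence: 11 steps (steps 1–10, then 18).

Steps most likely to fail:

1. Step 2. The cycloaddition may stall at the fully substituted diene terminus, so that desilylation of the diene, oligomerisation of the ynoate or open-chain Michael adducts take over. Fallback from 1 to 6: mesityl oxide 1 is condensed with ethyl acetoacetate (BF3·OEt2, or NaOEt in EtOH) in a Michael addition/aldol condensation to ethyl 2,6,6-trimethyl-4-oxocyclohex-2-ene-1-carboxylate F1. F1 is converted into its extended dienolate (KOtBu, THF/tBuOH, 0 °C) and quenched inversely into cold aqueous acetic acid; kinetic C-protonation between the ketone and the ring alkene moves the double bond into conjugation with the ester and returns to 6.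

2. Step 10. Bromination of the tetrasubstituted ring alkene may compete with attack on the furan, and the Z to E equilibration of the enedicarbonyl unit may remain incomplete. Fallback from 10 to 18, with no oxidant: bromide 10 is alkylated with 1-lithio-1-methoxyallene (methoxyallene, n-BuLi, THF, −40 °C) to tert-butyl{[(1R)-4-(2-methoxybuta-2,3-dien-1-yl)-3,5,5-trimethylcyclohex-3-en-1-yl]oxy}dimethylsilane F5. Mild acid (0.1 M H2SO4, THF, 0 °C) unmasks the vinyl ketone 1-[(4R)-4-(tert-butyldimethylsilyloxy)-2,6,6-trimethylcyclohex-1-en-1-yl]but-3-en-2-one F6. A Morita–Baylis–Hillman reaction with dimethoxyacetaldehyde (DABCO, THF/H2O) gives 1-[(4R)-4-(tert-butyldimethylsilyloxy)-2,6,6-trimethylcyclohex-1-en-1-yl]-4-hydroxy-5,5-dimethoxy-3-methylidenepentan-2-one F7. Esterification with 14 (DCC, DMAP) gives the secondary ester 1,1-dimethoxy-3-methylidene-4-oxo-5-[(4R)-4-(tert-butyldimethylsilyloxy)-2,6,6-trimethylcyclohex-1-en-1-yl]pentan-2-yl (2E)-dodec-2-enoate F8. DABCO-mediated allylic transposition (two SN2′ events, thermodynamic control) moves the acyloxy group to the primary carbon and gives (2E)-2-{2-[(4R)-4-(tert-butyldimethylsilyloxy)-2,6,6-trimethylcyclohex-1-en-1-yl]acetyl}-4,4-dimethoxybut-2-en-1-yl (2E)-dodec-2-enoate F9. Aqueous HF in MeCN removes the acetal and the silyl ether and returns to 18.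

3. Step 3. The enzyme panel may give low enantioselectivity, or the β,γ-unsaturated ketone may isomerise in the buffer before it is reduced. Fallback from 6 to 7: reduction with NaBH4/CeCl3 (MeOH, −40 °C) gives racemic ethyl 4-hydroxy-2,6,6-trimethylcyclohex-1-ene-1-carboxylate F2. Lipase-catalysed transesterification with vinyl acetate (Burkholderia cepacia lipase, tBuOMe) should, by the usual empirical rule for secondary alcohols, acetylate the (R)-enantiomer to ethyl (4R)-4-acetoxy-2,6,6-trimethylcyclohex-1-ene-1-carboxylate F3 and leave ethyl (4S)-4-hydroxy-2,6,6-trimethylcyclohex-1-ene-1-carboxylate F4. After separation, F3 is deacetylated (K2CO3, EtOH) to 7.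

## Further compounds

F1 | step 2 | ethyl 2,6,6-trimethyl-4-oxocyclohex-2-ene-1-carboxylate (racemic) | CCOC(=O)C1C(C)=CC(=O)CC1(C)C
F2 | step 3 | ethyl 4-hydroxy-2,6,6-trimethylcyclohex-1-ene-1-carboxylate (racemic) | CCOC(=O)C1=C(C)CC(O)CC1(C)C
F3 | step 3 | ethyl (4R)-4-acetoxy-2,6,6-trimethylcyclohex-1-ene-1-carboxylate | CCOC(=O)C1=C(C)C[C@@H](OC(C)=O)CC1(C)C
F4 | step 3 | ethyl (4S)-4-hydroxy-2,6,6-trimethylcyclohex-1-ene-1-carboxylate | CCOC(=O)C1=C(C)C[C@H](O)CC1(C)C
F5 | step 10 | tert-butyl{[(1R)-4-(2-methoxybuta-2,3-dien-1-yl)-3,5,5-trimethylcyclohex-3-en-1-yl]oxy}dimethylsilane | C=C=C(OC)CC1=C(C)C[C@@H](O[Si](C)(C)C(C)(C)C)CC1(C)C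
F6 | step 10 | 1-[(4R)-4-(tert-butyldimethylsilyloxy)-2,6,6-trimethylcyclohex-1-en-1-yl]but-3-en-2-one | C=CC(=O)CC1=C(C)C[C@@H](O[Si](C)(C)C(C)(C)C)CC1(C)C
F7 | step 10 | 1-[(4R)-4-(tert-butyldimethylsilyloxy)-2,6,6-trimethylcyclohex-1-en-1-yl]-4-hydroxy-5,5-dimethoxy-3-methylidenepentan-2-one (both carbinol epimers) | COC(OC)C(O)C(=C)C(=O)CC1=C(C)C[C@@H](O[Si](C)(C)C(C)(C)C)CC1(C)C
F8 | step 10 | 1,1-dimethoxy-3-methylidene-4-oxo-5-[(4R)-4-(tert-butyldimethylsilyloxy)-2,6,6-trimethylcyclohex-1-en-1-yl]pentan-2-yl (2E)-dodec-2-enoate (both epimers) | CCCCCCCCC/C=C/C(=O)OC(C(OC)OC)C(=C)C(=O)CC1=C(C)C[C@@H](O[Si](C)(C)C(C)(C)C)CC1(C)C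
F9 | step 10 | (2E)-2-{2-[(4R)-4-(tert-butyldimethylsilyloxy)-2,6,6-trimethylcyclohex-1-en-1-yl]acetyl}-4,4-dimethoxybut-2-en-1-yl (2E)-dodec-2-enoate | CCCCCCCCC/C=C/C(=O)OC\C(=C/C(OC)OC)C(=O)CC1=C(C)C[C@@H](O[Si](C)(C)C(C)(C)C)CC1(C)C
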